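**Retrosynthetic overview**

1. The target is an ent-labdane (labdane numbering: ring A = C1–C5, C10; ring B = C5–C10; side chain C11–C16; C17 on C8; C20 on C10). The endgame is PMB removal, diacetylation, 1,2-reduction of a 7-en-6-one and unmasking of a 6-silyloxy-5,7-diene.
2. The (E)-C11=C12 bond comes from a Julia–Kocienski olefination of a C11 aldehyde on C9 with a C12–C16 sulfone; C13 is set by a palladium-catalysed asymmetric etherification of isoprene monoxide.
3. Ring B is closed by forming C7–C8 and C9–C10 together in a catalytic enantioselective Diels–Alder reaction of a ring-A 2-silyloxydiene (C7=C6(OSi)–C5=C10, from β-cyclocitral) with a 4-silyloxybut-2-ynoate (C17–C8≡C9–C11).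
4. Enabling feature: ring B is a cyclohexene with oxygen on C6, the C7=C8 double bond, C17 on C8, C11 on C9 and a quaternary C10 shared with ring A. This is the 1,4-cyclohexadiene adduct of a 2-oxy-diene and an ynoate after two proton shifts.
5. Ring order: ring A is bought, ring B is made in the key step. Stereochemical relay: C10 (catalyst), then C9, C5 and C6 (each reagent attacks anti to the C10 methyl); C13 comes from the building block.

Key step: step 5

Remarks: TBS = tert-butyldimethylsilyl, TES = triethylsilyl, PMB = 4-methoxybenzyl, PT = 1-phenyl-1H-tetrazol-5-yl; compounds 1, 6 and 14 are taken as commercial.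
Assumption: the sense of induction of the step 9 catalyst is assigned by analogy; both chiral catalysts (steps 5 and 9) are available as either enantiomer, so the route is unchanged if the antipode is needed in step 9.

**Route**

Step 1
Reactants: 1 β-cyclocitral
Product: 2 1-(2,6,6-trimethylcyclohex-1-en-1-yl)ethan-1-ol (racemic)
Conditions: MeMgBr, THF, 0 °C; aq. NH4Cl
Reagents that add atoms: methylmagnesium bromide, C[Mg]Br
Why: 1,2-addition of a Grignard reagent to the hindered, non-enolisable enal should give the allylic alcohol; its stereocentre is racemic and is removed in step 2.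

Step 2
Reactants: 2 1-(2,6,6-trimethylcyclohex-1-en-1-yl)ethan-1-ol
Product: 3 1-(2,6,6-trimethylcyclohex-1-en-1-yl)ethan-1-one
Conditions: Dess–Martin periodinane, CH2Cl2, rt
Reagents that add atoms: none
Why: Dess–Martin oxidation of a secondary allylic alcohol gives the enone under neutral conditions without moving the tetrasubstituted double bond.

Step 3
Reactants: 3 1-(2,6,6-trimethylcyclohex-1-en-1-yl)ethan-1-one
Product: 5 tert-butyl(dimethyl){[1-(2,6,6-trimethylcyclohex-1-en-1-yl)ethenyl]oxy}silane, via lithium enolate 4 (not isolated)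
Conditions: LiN(iPr)2 (LDA), THF, −78 °C; TBSOTf, −78 → 0 °C
Reagents that add atoms: tert-butyldimethylsilyl trifluoromethanesulfonate, CC(C)(C)[Si](C)(C)OS(=O)(=O)C(F)(F)F
Why: kinetic deprotonation of the enone at the acetyl methyl group gives the cross-conjugated enolate, and O-silylation (silyl enol ether formation) gives the 2-silyloxy-1,3-diene; no stereocentre is formed.

Step 4
Reactants: 6 tert-butyl(dimethyl)(prop-2-yn-1-yloxy)silane
Product: 8 methyl 4-[(tert-butyldimethylsilyl)oxy]but-2-ynoate, via lithium acetylide 7 (not isolated)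
Conditions: n-BuLi, THF, −78 °C; ClCO2Me, −78 → 0 °C
Reagents that add atoms: methyl chloroformate, COC(=O)Cl
Why: C-acylation of a lithium acetylide with a chloroformate is the standard route to 2-ynoates.

Step 5
Reactants: 5 tert-butyl(dimethyl){[1-(2,6,6-trimethylcyclohex-1-en-1-yl)ethenyl]oxy}silane; 8 methyl 4-[(tert-butyldimethylsilyl)oxy]but-2-ynoate
Product: 9 methyl (8aR)-4-[(tert-butyldimethylsilyl)oxy]-2-{[(tert-butyldimethylsilyl)oxy]methyl}-5,5,8a-trimethyl-3,5,6,7,8,8a-hexahydronaphthalene-1-carboxylate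
Conditions: 3,3-diphenyl-1-(2-methylphenyl)tetrahydro-1H,3H-pyrrolo[1,2-c][1,3,2]oxazaborole (15 mol%, the enantiomer that delivers (8aR)-9), AlBr3 (12 mol%), CH2Cl2, −78 → −20 °C
Reagents that add atoms: none
Why: Proposed new method: the AlBr3-activated cationic oxazaborolidine binds the ester carbonyl of 8, and the electron-rich 2-silyloxydiene 5 adds in a concerted but strongly asynchronous (Mukaiyama–Michael-like) [4+2] cycloaddition in which the unsubstituted terminus C7 bonds to the β-carbon C8 ahead of the tetrasubstituted terminus C10 closing onto the α-carbon C9. The closest known reaction types are the thermal Diels–Alder reaction of 2,6,6-trimethyl-1-vinylcyclohexene with acetylenic esters and the oxazaborolidinium-catalysed enantioselective Diels–Alder reactions of 2-silyloxydienes and of acetylenic carbonyl dienophiles, which have not been shown on a diene with a tetrasubstituted terminus. Ring B is closed as a six-membered ring by intermolecular [4+2] annulation onto the C5=C10 alkene of ring A, suprafacial on both partners. The only new stereocentre, quaternary C10, is set by the catalyst: its aryl group shields one face of the bound ynoate, and the bulky ring A of the diene is expected to stay away from the boron-bound carbonyl, so one enantiotopic face of C5=C10 is attacked. The step needs regioselectivity (C7 to C8, C10 to C9), which is secured by the 2-silyloxy group making C7 the nucleophilic terminus and by the ester on the alkyne carbon that becomes C9; an alkyne dienophile has no endo/exo issue. The adduct keeps a silyl enol ether at C6 and a tetrasubstituted enoate at C8=C9, so every carbon of ring B carries the function used later.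

Step 6
Reactants: 9 methyl (8aR)-4-[(tert-butyldimethylsilyl)oxy]-2-{[(tert-butyldimethylsilyl)oxy]methyl}-5,5,8a-trimethyl-3,5,6,7,8,8a-hexahydronaphthalene-1-carboxylate
Product: 11 methyl (1S,8aS)-4-[(tert-butyldimethylsilyl)oxy]-2-{[(tert-butyldimethylsilyl)oxy]methyl}-5,5,8a-trimethyl-1,5,6,7,8,8a-hexahydronaphthalene-1-carboxylate, via lithium trienolate 10 (not isolated)
Conditions: LiN(iPr)2 (LDA), THF/HMPA, −78 °C; AcOH in THF, −78 °C
Reagents that add atoms: none
Why: deconjugative isomerisation by kinetic protonation of an extended ester enolate: the doubly allylic C7–H is the most acidic proton (the polar cosolvent suppresses ester-directed deprotonation of the silyloxymethyl group), and the trienolate is protonated at the α-carbon C9 from the face opposite the C10 methyl, which sets H-9 trans to that methyl and leaves a 6-silyloxy-5,7-diene.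

Step 7
Reactants: 11 methyl (1S,8aS)-4-[(tert-butyldimethylsilyl)oxy]-2-{[(tert-butyldimethylsilyl)oxy]methyl}-5,5,8a-trimethyl-1,5,6,7,8,8a-hexahydronaphthalene-1-carboxylate
Product: 12 [(1S,8aS)-4-[(tert-butyldimethylsilyl)oxy]-2-{[(tert-butyldimethylsilyl)oxy]methyl}-5,5,8a-trimethyl-1,5,6,7,8,8a-hexahydronaphthalen-1-yl]methanol
Conditions: LiAlH4, Et2O, 0 °C; Na2SO4·10H2O quench
Reagents that add atoms: none
Why: LiAlH4 reduces the unconjugated methyl ester to the primary alcohol and leaves the silyl enol ether and silyl ether intact; after reduction C9 is no longer α to a carbonyl.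

Step 8
Reactants: 12 [(1S,8aS)-4-[(tert-butyldimethylsilyl)oxy]-2-{[(tert-butyldimethylsilyl)oxy]methyl}-5,5,8a-trimethyl-1,5,6,7,8,8a-hexahydronaphthalen-1-yl]methanol
Product: 13 (1S,8aS)-4-[(tert-butyldimethylsilyl)oxy]-2-{[(tert-butyldimethylsilyl)oxy]methyl}-5,5,8a-trimethyl-1,5,6,7,8,8a-hexahydronaphthalene-1-carbaldehyde
Conditions: Dess–Martin periodinane, pyridine, CH2Cl2, 0 °C
Reagents that add atoms: none
Why: buffered Dess–Martin oxidation gives the β,γ-unsaturated aldehyde under non-basic conditions, so the C9 stereocentre should survive; the aldehyde is used at once.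

Step 9
Reactants: 14 2-methyl-2-vinyloxirane (racemic)
Product: 15 (2S)-2-[(4-methoxybenzyl)oxy]-2-methylbut-3-en-1-ol
Conditions: Pd2(dba)3·CHCl3 (1 mol%), (R,R)-N,N'-(cyclohexane-1,2-diyl)bis[2-(diphenylphosphanyl)benzamide] (3 mol%), BEt3 (1 mol%), 4-methoxybenzyl alcohol, CH2Cl2, rt
Reagents that add atoms: 4-methoxybenzyl alcohol, COc1ccc(CO)cc1
Why: dynamic kinetic asymmetric allylic etherification (Tsuji–Trost type) of the racemic vinyl epoxide: the equilibrating π-allyl palladium intermediates are captured at the tertiary terminus by the boron-activated alcohol, and the chiral bisphosphine sets the C13 stereocentre (the ligand enantiomer that delivers the (S)-ether is used).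

Step 10
Reactants: 15 (2S)-2-[(4-methoxybenzyl)oxy]-2-methylbut-3-en-1-ol
Product: 16 5-({(2S)-2-[(4-methoxybenzyl)oxy]-2-methylbut-3-en-1-yl}sulfanyl)-1-phenyl-1H-tetrazole
Conditions: 1-phenyl-1H-tetrazole-5-thiol, PPh3, DIAD, THF, 0 °C → rt
Reagents that add atoms: 1-phenyl-1H-tetrazole-5-thiol, Sc1nnnn1-c1ccccc1
Why: Mitsunobu thioetherification at the primary carbon (SN2 at CH2) leaves the adjacent stereocentre untouched.

Step 11
Reactants: 16 5-({(2S)-2-[(4-methoxybenzyl)oxy]-2-methylbut-3-en-1-yl}sulfanyl)-1-phenyl-1H-tetrazole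
Product: 17 5-({(2S)-2-[(4-methoxybenzyl)oxy]-2-methylbut-3-en-1-yl}sulfonyl)-1-phenyl-1H-tetrazole
Conditions: (NH4)6Mo7O24·4H2O (10 mol%), 30% aq. H2O2, EtOH, 0 °C → rt
Reagents that add atoms: hydrogen peroxide, OO
Why: molybdate-catalysed peroxide oxidation of the sulfide to the sulfone should spare the terminal vinyl group and the PMB ether.

Step 12
Reactants: 13 (1S,8aS)-4-[(tert-butyldimethylsilyl)oxy]-2-{[(tert-butyldimethylsilyl)oxy]methyl}-5,5,8a-trimethyl-1,5,6,7,8,8a-hexahydronaphthalene-1-carbaldehyde; 17 5-({(2S)-2-[(4-methoxybenzyl)oxy]-2-methylbut-3-en-1-yl}sulfonyl)-1-phenyl-1H-tetrazole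
Product: 19 (1S,8aS)-4-[(tert-butyldimethylsilyl)oxy]-2-{[(tert-butyldimethylsilyl)oxy]methyl}-1-[(1E,3S)-3-[(4-methoxybenzyl)oxy]-3-methylpenta-1,4-dien-1-yl]-5,5,8a-trimethyl-1,5,6,7,8,8a-hexahydronaphthalene, via metalated sulfone 18 (not isolated)
Conditions: 17, KN(SiMe3)2, THF, −78 °C, 20 min; then 13, −78 → −20 °C; aq. NH4Cl
Reagents that add atoms: none
Why: Julia–Kocienski olefination (addition of the metalated sulfone to the aldehyde, Smiles rearrangement, loss of SO2 and the tetrazololate) should give the (E)-C11=C12 alkene because both partners are α-branched; C9 and C13 are not involved.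

Step 13
Reactants: 19 (1S,8aS)-4-[(tert-butyldimethylsilyl)oxy]-2-{[(tert-butyldimethylsilyl)oxy]methyl}-1-[(1E,3S)-3-[(4-methoxybenzyl)oxy]-3-methylpenta-1,4-dien-1-yl]-5,5,8a-trimethyl-1,5,6,7,8,8a-hexahydronaphthalene
Product: 20 (4S,4aS,8aR)-3-(hydroxymethyl)-4-[(1E,3S)-3-[(4-methoxybenzyl)oxy]-3-methylpenta-1,4-dien-1-yl]-4a,8,8-trimethyl-4a,5,6,7,8,8a-hexahydronaphthalen-1(4H)-one
Conditions: TBAF, AcOH (1:1), THF, 0 °C → rt
Reagents that add atoms: none
Why: fluoride cleaves the dienol silyl ether and the primary silyl ether, and the cross-conjugated enolate is protonated at C5 from the face opposite the C10 methyl to give the trans-fused 7-en-6-one (also the expected thermodynamic epimer); the acetic acid buffer protects the doubly allylic H-9.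

Step 14
Reactants: 20 (4S,4aS,8aR)-3-(hydroxymethyl)-4-[(1E,3S)-3-[(4-methoxybenzyl)oxy]-3-methylpenta-1,4-dien-1-yl]-4a,8,8-trimethyl-4a,5,6,7,8,8a-hexahydronaphthalen-1(4H)-one
Product: 21 (1S,4S,4aS,8aR)-3-(hydroxymethyl)-4-[(1E,3S)-3-[(4-methoxybenzyl)oxy]-3-methylpenta-1,4-dien-1-yl]-4a,8,8-trimethyl-1,4,4a,5,6,7,8,8a-octahydronaphthalen-1-ol
Conditions: NaBH4, CeCl3·7H2O, MeOH, −40 → 0 °C
Reagents that add atoms: none
Why: Luche reduction is 1,2-selective, and hydride attacks the C6 carbonyl from the face opposite the C10 methyl and the axial C4 methyl, so the new hydroxyl is axial and cis to the C10 methyl as the target requires.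

Step 15
Reactants: 21 (1S,4S,4aS,8aR)-3-(hydroxymethyl)-4-[(1E,3S)-3-[(4-methoxybenzyl)oxy]-3-methylpenta-1,4-dien-1-yl]-4a,8,8-trimethyl-1,4,4a,5,6,7,8,8a-octahydronaphthalen-1-ol
Product: 22 [(1S,4S,4aR,8aS)-4-acetoxy-1-[(1E,3S)-3-[(4-methoxybenzyl)oxy]-3-methylpenta-1,4-dien-1-yl]-5,5,8a-trimethyl-1,4,4a,5,6,7,8,8a-octahydronaphthalen-2-yl]methyl acetate
Conditions: Ac2O, pyridine, DMAP (cat.), CH2Cl2, rt
Reagents that add atoms: acetic anhydride, CC(=O)OC(C)=O
Why: DMAP-catalysed acetylation esterifies the primary allylic and the hindered secondary allylic alcohol, while the tertiary C13 oxygen stays protected as its PMB ether.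

Step 16
Reactants: 22 [(1S,4S,4aR,8aS)-4-acetoxy-1-[(1E,3S)-3-[(4-methoxybenzyl)oxy]-3-methylpenta-1,4-dien-1-yl]-5,5,8a-trimethyl-1,4,4a,5,6,7,8,8a-octahydronaphthalen-2-yl]methyl acetate
Product: 23 [(1S,4S,4aR,8aS)-4-acetoxy-1-[(1E,3S)-3-hydroxy-3-methylpenta-1,4-dien-1-yl]-5,5,8a-trimethyl-1,4,4a,5,6,7,8,8a-octahydronaphthalen-2-yl]methyl acetate (CNP0103498.1)
Conditions: DDQ, CH2Cl2/pH 7 phosphate buffer, 0 °C
Reagents that add atoms: none
Why: oxidative cleavage of the PMB ether with DDQ in buffered wet dichloromethane frees the tertiary alcohol under neutral conditions that should spare the allylic acetates and the skipped diene.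

**Compound list**

1 | β-cyclocitral (2,6,6-trimethylcyclohex-1-ene-1-carbaldehyde) | CC1=C(C=O)C(C)(C)CCC1 | starting material
2 | 1-(2,6,6-trimethylcyclohex-1-en-1-yl)ethan-1-ol (racemic) | CC(O)C1=C(C)CCCC1(C)C | intermediate
3 | 1-(2,6,6-trimethylcyclohex-1-en-1-yl)ethan-1-one | CC(=O)C1=C(C)CCCC1(C)C | intermediate
4 | lithium 1-(2,6,6-trimethylcyclohex-1-en-1-yl)ethen-1-olate (not isolated) | [Li+].C=C([O-])C1=C(C)CCCC1(C)C | intermediate
5 | tert-butyl(dimethyl){[1-(2,6,6-trimethylcyclohex-1-en-1-yl)ethenyl]oxy}silane | C=C(O[Si](C)(C)C(C)(C)C)C1=C(C)CCCC1(C)C | intermediate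
6 | tert-butyl(dimethyl)(prop-2-yn-1-yloxy)silane | C#CCO[Si](C)(C)C(C)(C)C | starting material
7 | lithium acetylide of 6 (not isolated) | [Li+].[C-]#CCO[Si](C)(C)C(C)(C)C | intermediate
8 | methyl 4-[(tert-butyldimethylsilyl)oxy]but-2-ynoate | COC(=O)C#CCO[Si](C)(C)C(C)(C)C | intermediate
9 | methyl (8aR)-4-[(tert-butyldimethylsilyl)oxy]-2-{[(tert-butyldimethylsilyl)oxy]methyl}-5,5,8a-trimethyl-3,5,6,7,8,8a-hexahydronaphthalene-1-carboxylate | COC(=O)C1=C(CO[Si](C)(C)C(C)(C)C)CC(O[Si](C)(C)C(C)(C)C)=C2C(C)(C)CCC[C@@]12C | intermediate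
10 | lithium trienolate of 9 (deprotonated at C7; not isolated) | [Li+].COC([O-])=C1C(CO[Si](C)(C)C(C)(C)C)=CC(O[Si](C)(C)C(C)(C)C)=C2C(C)(C)CCC[C@@]12C | intermediate
11 | methyl (1S,8aS)-4-[(tert-butyldimethylsilyl)oxy]-2-{[(tert-butyldimethylsilyl)oxy]methyl}-5,5,8a-trimethyl-1,5,6,7,8,8a-hexahydronaphthalene-1-carboxylate | COC(=O)[C@@H]1C(CO[Si](C)(C)C(C)(C)C)=CC(O[Si](C)(C)C(C)(C)C)=C2C(C)(C)CCC[C@@]12C | intermediate
12 | [(1S,8aS)-4-[(tert-butyldimethylsilyl)oxy]-2-{[(tert-butyldimethylsilyl)oxy]methyl}-5,5,8a-trimethyl-1,5,6,7,8,8a-hexahydronaphthalen-1-yl]methanol | OC[C@@H]1C(CO[Si](C)(C)C(C)(C)C)=CC(O[Si](C)(C)C(C)(C)C)=C2C(C)(C)CCC[C@@]12C | intermediate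
13 | (1S,8aS)-4-[(tert-butyldimethylsilyl)oxy]-2-{[(tert-butyldimethylsilyl)oxy]methyl}-5,5,8a-trimethyl-1,5,6,7,8,8a-hexahydronaphthalene-1-carbaldehyde | O=C[C@@H]1C(CO[Si](C)(C)C(C)(C)C)=CC(O[Si](C)(C)C(C)(C)C)=C2C(C)(C)CCC[C@@]12C | intermediate
14 | 2-methyl-2-vinyloxirane (isoprene monoxide, racemic) | CC1(C=C)CO1 | starting material
15 | (2S)-2-[(4-methoxybenzyl)oxy]-2-methylbut-3-en-1-ol | C=C[C@](C)(OCc1ccc(OC)cc1)CO | intermediate
16 | 5-({(2S)-2-[(4-methoxybenzyl)oxy]-2-methylbut-3-en-1-yl}sulfanyl)-1-phenyl-1H-tetrazole | C=C[C@](C)(OCc1ccc(OC)cc1)CSc1nnnn1-c1ccccc1 | intermediate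
17 | 5-({(2S)-2-[(4-methoxybenzyl)oxy]-2-methylbut-3-en-1-yl}sulfonyl)-1-phenyl-1H-tetrazole | C=C[C@](C)(OCc1ccc(OC)cc1)CS(=O)(=O)c1nnnn1-c1ccccc1 | intermediate
18 | potassium salt of the α-sulfonyl carbanion of 17 (not isolated) | [K+].C=C[C@](C)(OCc1ccc(OC)cc1)[CH-]S(=O)(=O)c1nnnn1-c1ccccc1 | intermediate
19 | (1S,8aS)-4-[(tert-butyldimethylsilyl)oxy]-2-{[(tert-butyldimethylsilyl)oxy]methyl}-1-[(1E,3S)-3-[(4-methoxybenzyl)oxy]-3-methylpenta-1,4-dien-1-yl]-5,5,8a-trimethyl-1,5,6,7,8,8a-hexahydronaphthalene | C=C[C@](C)(OCc1ccc(OC)cc1)/C=C/[C@@H]1C(CO[Si](C)(C)C(C)(C)C)=CC(O[Si](C)(C)C(C)(C)C)=C2C(C)(C)CCC[C@@]12C | intermediate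
20 | (4S,4aS,8aR)-3-(hydroxymethyl)-4-[(1E,3S)-3-[(4-methoxybenzyl)oxy]-3-methylpenta-1,4-dien-1-yl]-4a,8,8-trimethyl-4a,5,6,7,8,8a-hexahydronaphthalen-1(4H)-one | C=C[C@](C)(OCc1ccc(OC)cc1)/C=C/[C@@H]1C(CO)=CC(=O)[C@@H]2C(C)(C)CCC[C@@]12C | intermediate
21 | (1S,4S,4aS,8aR)-3-(hydroxymethyl)-4-[(1E,3S)-3-[(4-methoxybenzyl)oxy]-3-methylpenta-1,4-dien-1-yl]-4a,8,8-trimethyl-1,4,4a,5,6,7,8,8a-octahydronaphthalen-1-ol | C=C[C@](C)(OCc1ccc(OC)cc1)/C=C/[C@@H]1C(CO)=C[C@H](O)[C@@H]2C(C)(C)CCC[C@@]12C | intermediate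
22 | [(1S,4S,4aR,8aS)-4-acetoxy-1-[(1E,3S)-3-[(4-methoxybenzyl)oxy]-3-methylpenta-1,4-dien-1-yl]-5,5,8a-trimethyl-1,4,4a,5,6,7,8,8a-octahydronaphthalen-2-yl]methyl acetate | C=C[C@](C)(OCc1ccc(OC)cc1)/C=C/[C@@H]1C(COC(C)=O)=C[C@H](OC(C)=O)[C@@H]2C(C)(C)CCC[C@@]12C | intermediate
23 | [(1S,4S,4aR,8aS)-4-acetoxy-1-[(1E,3S)-3-hydroxy-3-methylpenta-1,4-dien-1-yl]-5,5,8a-trimethyl-1,4,4a,5,6,7,8,8a-octahydronaphthalen-2-yl]methyl acetate (CNP0103498.1) | C=C[C@](C)(O)/C=C/[C@@H]1C(COC(C)=O)=C[C@H](OC(C)=O)[C@@H]2C(C)(C)CCC[C@@]12C | target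

**Step count and risks**

Total step count: 16. Longest linear sequence: 12 steps (steps 1, 2, 3, 5, 6, 7, 8, 12, 13, 14, 15, 16).

The three steps most likely to fail:

1. Step 5 (bears the label). The twisted diene may react too slowly with the catalyst-bound ynoate. The reaction may also stop at the open-chain Mukaiyama–Michael stage through silyl transfer, or the catalyst may discriminate the two faces of C5=C10 poorly. The fallback uses known chemistry, sets out from 5 and 8 and returns at 12. The uncatalysed thermal Diels–Alder reaction (toluene, 140 °C, sealed tube, BHT), the reaction type by which 2,6,6-trimethyl-1-vinylcyclohexene adds acetylenic esters, should give the racemic cycloadduct F1. The conditions of steps 6 and 7 then give the racemic deconjugated ester F2 and the racemic primary alcohol F3. Esterification of F3 with (S)-2-methoxy-2-phenylacetic acid (DCC, DMAP, CH2Cl2) gives two diastereomeric esters, which are separated by chromatography. Reduction of the diastereomer with the (1S,8aS) ring, the (S)-O-methylmandelate F4, with LiAlH4 returns 12 as a single enantiomer.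

2. Step 6. The base may deprotonate the silyloxymethyl group cis to the ester instead of C7. The trienolate may be protonated at C7 or C5 instead of C9, or from the wrong face. The fallback moves the double bond at the ketone oxidation level under thermodynamic control; it sets out from 9 and returns at 21. Selective cleavage of the silyl enol ether (TBAF 1 equiv, AcOH, THF, −20 °C) gives the β,γ-unsaturated keto ester F5. DBU in toluene equilibrates it into conjugation with the ketone to give the 7-en-6-one ester F6. Luche reduction gives the axial allylic alcohol F7, and TESOTf with 2,6-lutidine gives the triethylsilyl ether F8. DIBAL-H (CH2Cl2, −78 °C) gives the aldehyde F9. Julia–Kocienski olefination with 17 under the conditions of step 12 gives the fully protected triene F10, and TBAF in THF removes both silyl groups to give 21.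

3. Step 12. The basic sulfonyl anion may enolise or epimerise aldehyde 13 at C9. Metalated 17 may lose 4-methoxybenzyl oxide by β-elimination, and the E selectivity may be incomplete. The fallback reverses the polarity of the olefination so that neither an enolisable aldehyde nor a β-alkoxy sulfone is used; it sets out from 12 and 15 and returns at 21. Mitsunobu reaction of 12 with 1-phenyl-1H-tetrazole-5-thiol gives the ring sulfide F11. TBAF/AcOH gives the enone alcohol F12, Luche reduction gives the diol F13, and TBSOTf with 2,6-lutidine gives the bis-silyl ether F14. Molybdate/H2O2 oxidation gives the ring sulfone F15. Dess–Martin oxidation of 15 gives the non-enolisable aldehyde (2S)-2-[(4-methoxybenzyl)oxy]-2-methylbut-3-enal F16. Metalation of F15 with KN(SiMe3)2 and addition of F16 gives the protected triene F17, and TBAF removes both silyl groups to give 21.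

Further compounds
F1 | step 5 | racemic methyl 4-[(tert-butyldimethylsilyl)oxy]-2-{[(tert-butyldimethylsilyl)oxy]methyl}-5,5,8a-trimethyl-3,5,6,7,8,8a-hexahydronaphthalene-1-carboxylate (both enantiomers written) | COC(=O)C1=C(CO[Si](C)(C)C(C)(C)C)CC(O[Si](C)(C)C(C)(C)C)=C2C(C)(C)CCC[C@@]12C.COC(=O)C1=C(CO[Si](C)(C)C(C)(C)C)CC(O[Si](C)(C)C(C)(C)C)=C2C(C)(C)CCC[C@]12C
F2 | step 5 | racemic methyl (1S*,8aS*)-4-[(tert-butyldimethylsilyl)oxy]-2-{[(tert-butyldimethylsilyl)oxy]methyl}-5,5,8a-trimethyl-1,5,6,7,8,8a-hexahydronaphthalene-1-carboxylate (both enantiomers written) | COC(=O)[C@@H]1C(CO[Si](C)(C)C(C)(C)C)=CC(O[Si](C)(C)C(C)(C)C)=C2C(C)(C)CCC[C@@]12C.COC(=O)[C@H]1C(CO[Si](C)(C)C(C)(C)C)=CC(O[Si](C)(C)C(C)(C)C)=C2C(C)(C)CCC[C@]12C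
F3 | step 5 | racemic [(1S*,8aS*)-4-[(tert-butyldimethylsilyl)oxy]-2-{[(tert-butyldimethylsilyl)oxy]methyl}-5,5,8a-trimethyl-1,5,6,7,8,8a-hexahydronaphthalen-1-yl]methanol (both enantiomers written) | OC[C@@H]1C(CO[Si](C)(C)C(C)(C)C)=CC(O[Si](C)(C)C(C)(C)C)=C2C(C)(C)CCC[C@@]12C.OC[C@H]1C(CO[Si](C)(C)C(C)(C)C)=CC(O[Si](C)(C)C(C)(C)C)=C2C(C)(C)CCC[C@]12C
F4 | step 5 | (2S)-2-methoxy-2-phenylacetate of 12 | CO[C@H](C(=O)OC[C@@H]1C(CO[Si](C)(C)C(C)(C)C)=CC(O[Si](C)(C)C(C)(C)C)=C2C(C)(C)CCC[C@@]12C)c1ccccc1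
F5 | step 6 | β,γ-unsaturated keto ester from 9 (C6 ketone, C8=C9 enoate, H-5 trans to the C10 methyl) | COC(=O)C1=C(CO[Si](C)(C)C(C)(C)C)CC(=O)[C@@H]2C(C)(C)CCC[C@@]12C
F6 | step 6 | 7-en-6-one ester (H-9 and H-5 trans to the C10 methyl) | COC(=O)[C@@H]1C(CO[Si](C)(C)C(C)(C)C)=CC(=O)[C@@H]2C(C)(C)CCC[C@@]12C
F7 | step 6 | 6-hydroxy-7-ene ester (axial 6-OH cis to the C10 methyl) | COC(=O)[C@@H]1C(CO[Si](C)(C)C(C)(C)C)=C[C@H](O)[C@@H]2C(C)(C)CCC[C@@]12C
F8 | step 6 | 6-O-triethylsilyl ether of F7 | COC(=O)[C@@H]1C(CO[Si](C)(C)C(C)(C)C)=C[C@H](O[Si](CC)(CC)CC)[C@@H]2C(C)(C)CCC[C@@]12C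
F9 | step 6 | C11 aldehyde from F8 | O=C[C@@H]1C(CO[Si](C)(C)C(C)(C)C)=C[C@H](O[Si](CC)(CC)CC)[C@@H]2C(C)(C)CCC[C@@]12C
F10 | step 6 | 6-O-TES, 17-O-TBS, 13-O-PMB protected (11E)-triene | C=C[C@](C)(OCc1ccc(OC)cc1)/C=C/[C@@H]1C(CO[Si](C)(C)C(C)(C)C)=C[C@H](O[Si](CC)(CC)CC)[C@@H]2C(C)(C)CCC[C@@]12C
F11 | step 12 | PT sulfide of 12 | C(Sc1nnnn1-c1ccccc1)[C@@H]1C(CO[Si](C)(C)C(C)(C)C)=CC(O[Si](C)(C)C(C)(C)C)=C2C(C)(C)CCC[C@@]12C
F12 | step 12 | 7-en-6-one with 17-OH and C11 PT sulfide | C(Sc1nnnn1-c1ccccc1)[C@@H]1C(CO)=CC(=O)[C@@H]2C(C)(C)CCC[C@@]12C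
F13 | step 12 | 6,17-diol with C11 PT sulfide | C(Sc1nnnn1-c1ccccc1)[C@@H]1C(CO)=C[C@H](O)[C@@H]2C(C)(C)CCC[C@@]12C
F14 | step 12 | 6,17-bis-O-TBS ether of F13 | C(Sc1nnnn1-c1ccccc1)[C@@H]1C(CO[Si](C)(C)C(C)(C)C)=C[C@H](O[Si](C)(C)C(C)(C)C)[C@@H]2C(C)(C)CCC[C@@]12C
F15 | step 12 | PT sulfone from F14 | C(S(=O)(=O)c1nnnn1-c1ccccc1)[C@@H]1C(CO[Si](C)(C)C(C)(C)C)=C[C@H](O[Si](C)(C)C(C)(C)C)[C@@H]2C(C)(C)CCC[C@@]12C
F16 | step 12 | (2S)-2-[(4-methoxybenzyl)oxy]-2-methylbut-3-enal | C=C[C@](C)(OCc1ccc(OC)cc1)C=O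
F17 | step 12 | 6,17-bis-O-TBS, 13-O-PMB protected (11E)-triene | C=C[C@](C)(OCc1ccc(OC)cc1)/C=C/[C@@H]1C(CO[Si](C)(C)C(C)(C)C)=C[C@H](O[Si](C)(C)C(C)(C)C)[C@@H]2C(C)(C)CCC[C@@]12C
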